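Everything rests on taking apart the dihydrofuran ring and the acrylate together. In benzofuran numbering, C2 holds both ring oxygen O1 and the alpha-carbon of the acrylate, and the C3 oxygen sits cis to that carbon; this array is what results when a phenol closes onto the proximal carbon of an allene, CO is inserted at the middle allene carbon and the adjacent hydroxyl intercepts the acyl group. One palladium-mediated cascade on allenyl carbinol 8, a para-bromophenol carrying an ortho (R)-1-hydroxybuta-2,3-dienyl chain, should therefore make O1–C2, C(alpha)–C(=O) and the lactone C–O bond, closing the dihydrofuran ring and a cis-fused alpha-methylene lactone (10) that keeps C2 and C3 cis until ester and acetate are released.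

Key step: step 6

Remark on stereochemistry: the target is (2S,3S) with the C2 side chain and the C3 acetoxy group cis, and (S) at the side-chain carbinol. The (R) descriptor of carbinol 8 and the (S) descriptor at C3 from 10 onwards denote the same spatial arrangement, because C2 gains an oxygen and changes rank.

Assumption: (R)-BINOL/Ti(OiPr)4 directs the alkynylzinc to the Re face of aldehyde 2, as the mirror image of the sense associated with the (S)-ligand and aryl aldehydes. If the ortho-silyloxy group reverses the sense, the (S)-ligand is used instead.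

Remark on design: the phenol stays silylated until the allene is in place, since a free phenol would be aminomethylated during the homologation. Phenol 8 is released only immediately before the cascade. Bromine is kept as the C5 spectator because it is inert to phosphine-free divalent palladium, and it is exchanged for acetyl while the cis array is still locked in the lactone.

Step 1
Reactants: 1 5-bromo-2-hydroxybenzaldehyde
Product: 2 5-bromo-2-{[tri(propan-2-yl)silyl]oxy}benzaldehyde
Conditions: TIPSCl, imidazole, DMF, rt
Reagents that add atoms: chlorotri(propan-2-yl)silane (TIPSCl), CC(C)[Si](Cl)(C(C)C)C(C)C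
Why: Imidazole-promoted O-silylation of the phenol; the hindered triisopropylsilyl ether is chosen because it should survive the organozinc addition, the carbonate-mediated C-desilylation and the hot amine of the allene homologation, where a free phenol would be aminomethylated.

Step 2
Reactants: 2 5-bromo-2-{[tri(propan-2-yl)silyl]oxy}benzaldehyde; 3 ethynyltrimethylsilane
Product: 4 (1S)-1-(5-bromo-2-{[tri(propan-2-yl)silyl]oxy}phenyl)-3-(trimethylsilyl)prop-2-yn-1-ol
Conditions: 3 (3 equiv), Et2Zn (3 equiv), Cy2NH (5 mol %), Et2O, rt; (R)-BINOL (20 mol %), Ti(OiPr)4 (50 mol %); then 2, rt; aq. NH4Cl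
Reagents that add atoms: ethynyltrimethylsilane (3), C#C[Si](C)(C)C
Why: Catalytic asymmetric alkynylzinc addition to an aryl aldehyde under (R)-BINOL/Ti(OiPr)4 control, in which the (R)-ligand should deliver the alkynyl group to the Re face of the formyl group (the mirror image of the Si-face delivery known for the (S)-ligand), setting the carbinol centre that becomes C3; the centre is (S) in 4 only because the silylalkynyl branch outranks the aryl group.

Step 3
Reactants: 4 (1S)-1-(5-bromo-2-{[tri(propan-2-yl)silyl]oxy}phenyl)-3-(trimethylsilyl)prop-2-yn-1-ol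
Product: 5 (1R)-1-(5-bromo-2-{[tri(propan-2-yl)silyl]oxy}phenyl)prop-2-yn-1-ol
Conditions: K2CO3 (0.2 equiv), MeOH, 0 °C
Reagents that add atoms: none
Why: Methoxide-mediated protodesilylation of the alkynylsilane is fast at 0 °C while the hindered aryl silyl ether should persist; the stereocentre is not touched and its descriptor becomes (R) merely through the change in priorities.

Step 4
Reactants: 5 (1R)-1-(5-bromo-2-{[tri(propan-2-yl)silyl]oxy}phenyl)prop-2-yn-1-ol
Product: 7 (1R)-1-(5-bromo-2-{[tri(propan-2-yl)silyl]oxy}phenyl)buta-2,3-dien-1-ol, via propargylic amine 6 (not isolated)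
Conditions: (CH2O)n (2.5 equiv), Cy2NH (1.8 equiv), CuI (0.5 equiv), dioxane, reflux
Reagents that add atoms: formaldehyde (as paraformaldehyde), C=O
Why: Crabbé homologation: the alkynylcopper species formed with CuI adds to the iminium ion from formaldehyde and dicyclohexylamine to give Mannich base 6, whose 1,5-hydride shift (retro-imino-ene) expels the imine and leaves the terminal allene; free propargylic alcohols are tolerated, the carbinol centre is not involved, and the silyl ether keeps the phenol from being aminomethylated.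

Step 5
Reactants: 7 (1R)-1-(5-bromo-2-{[tri(propan-2-yl)silyl]oxy}phenyl)buta-2,3-dien-1-ol
Product: 8 4-bromo-2-[(1R)-1-hydroxybuta-2,3-dien-1-yl]phenol
Conditions: TBAF (1.1 equiv), AcOH (1.1 equiv), THF, 0 °C
Reagents that add atoms: none
Why: Fluoride cleavage of the aryl silyl ether, buffered with acetic acid so that the ortho-hydroxybenzylic allenyl alcohol never meets strong base or acid that could drive quinone methide formation; 8 is used at once in step 6.

Step 6
Reactants: 8 4-bromo-2-[(1R)-1-hydroxybuta-2,3-dien-1-yl]phenol; 9 carbon monoxide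
Product: 10 (3aS,8bS)-7-bromo-3-methylidene-3a,8b-dihydrofuro[3,2-b][1]benzofuran-2(3H)-one
Conditions: PdCl2(MeCN)2 (10 mol %), CuCl2 (3 equiv), NaOAc (3 equiv), CO (1 atm), AcOH, rt
Reagents that add atoms: carbon monoxide (9), [C-]#[O+]
Why: Proposed new method: divalent palladium should bind the allene double bond next to the carbinol, the acetate-buffered phenol oxygen should attack the inner allene carbon anti to the metal to leave a sigma-vinylpalladium on the central carbon, CO should insert, and the C3 hydroxyl should capture the acylpalladium before CuCl2 returns zerovalent palladium to the divalent state; the closest known reaction types are the PdCl2/CuCl2 alkoxycarbonylative cyclisation of gamma-allenols to 2-(tetrahydrofuran-2-yl)acrylates and the oxycarbonylative bicyclisation of pent-4-ene-1,3-diols to cis-fused bicyclic lactones, neither of which has been shown with a phenol closing onto an allene. The dihydrofuran ring closes in a 5-exo mode (bond O1–C2) and the lactone in a 5-exo acyl substitution (bonds C(alpha)–C(=O) and C(=O)–O). The one new stereocentre, C2, is controlled by the C3 carbinol centre, because only the acylpalladium that has the C2 side chain cis to the C3 hydroxyl can lactonise, the trans adduct having to return through reversible oxypalladation, so the (3aS,8bS) cis-fused lactone is expected. The step needs phenol attack at the inner carbon in preference to 5-endo attack of the C3 hydroxyl on the allene terminus, which the much higher acidity of the para-bromophenol under acetate buffering and the favourable exo geometry should secure. The aryl bromide is expected to stay untouched, as no phosphine is present and zerovalent palladium is reoxidised at once at room temperature.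

Step 7
Reactants: 10 (3aS,8bS)-7-bromo-3-methylidene-3a,8b-dihydrofuro[3,2-b][1]benzofuran-2(3H)-one
Product: 12 (3aS,8bS)-7-acetyl-3-methylidene-3a,8b-dihydrofuro[3,2-b][1]benzofuran-2(3H)-one, via enol ether 11 (not isolated)
Conditions: tributyl(1-ethoxyvinyl)stannane (1.3 equiv), PdCl2(PPh3)2 (5 mol %), toluene, 100 °C; then 1 M HCl, THF, rt
Reagents that add atoms: tributyl(1-ethoxyethenyl)stannane, CCCC[Sn](CCCC)(CCCC)C(=C)OCC; water, O
Why: Migita–Kosugi–Stille coupling of the aryl bromide with an acetyl anion equivalent, then mild acid hydrolysis of the enol ether; the coupling is placed on the rigid lactone, where C2 and C3 are tied cis in the bicycle and no benzylic acetate is yet present to be eliminated on heating.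

Step 8
Reactants: 12 (3aS,8bS)-7-acetyl-3-methylidene-3a,8b-dihydrofuro[3,2-b][1]benzofuran-2(3H)-one
Product: 15 methyl 2-[(2S,3S)-5-acetyl-3-(acetyloxy)-2,3-dihydro-1-benzofuran-2-yl]prop-2-enoate, via lithium carboxylate 13 (not isolated), via hydroxy ester 14 (not isolated)
Conditions: LiOH·H2O (1.05 equiv), THF–H2O, 0 °C; evaporate; MeI (3 equiv), DMF, rt; evaporate; Ac2O, pyridine, DMAP (5 mol %), 0 °C
Reagents that add atoms: lithium hydroxide, [Li+].[OH-]; iodomethane, CI; acetic anhydride, CC(=O)OC(C)=O
Why: Saponification of the strained lactone gives a carboxylate that cannot relactonise, SN2 methylation of that carboxylate and immediate pyridine/DMAP acetylation of the C3 hydroxyl then fix the open form; no bond to C2 or C3 is broken, so the cis (2S,3S) array is carried over unchanged.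

Step 9
Reactants: 15 methyl 2-[(2S,3S)-5-acetyl-3-(acetyloxy)-2,3-dihydro-1-benzofuran-2-yl]prop-2-enoate
Product: 16 methyl 2-[(2S,3S)-3-(acetyloxy)-5-[(1S)-1-hydroxyethyl]-2,3-dihydro-1-benzofuran-2-yl]prop-2-enoate
Conditions: RuCl[(S,S)-TsDPEN](p-cymene) (2 mol %), HCO2H–Et3N (5:2), EtOAc, rt
Reagents that add atoms: none
Why: Noyori–Ikariya asymmetric transfer hydrogenation of the aryl methyl ketone, in which the (S,S)-catalyst transfers hydride to the Re face of acetophenone-type ketones under catalyst control to set the (S)-carbinol, while the acidic formate medium should leave the acrylate and the benzylic acetate alone.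

Step 10
Reactants: 16 methyl 2-[(2S,3S)-3-(acetyloxy)-5-[(1S)-1-hydroxyethyl]-2,3-dihydro-1-benzofuran-2-yl]prop-2-enoate; 17 angelic acid
Product: 19 methyl 2-[(2S,3S)-3-(acetyloxy)-5-[(1S)-1-{[(2Z)-2-methylbut-2-enoyl]oxy}ethyl]-2,3-dihydro-1-benzofuran-2-yl]prop-2-enoate, via mixed anhydride 18 (not isolated)
Conditions: 17 (2 equiv), 2,4,6-trichlorobenzoyl chloride (2 equiv), Et3N (2.2 equiv), toluene, rt; then 16, 70 °C
Reagents that add atoms: angelic acid (17), C/C=C(/C)C(=O)O
Why: Yamaguchi esterification: the alcohol is acylated at oxygen by the preformed mixed anhydride, so the (S) centre is retained, and the DMAP-free variant in warm toluene is the protocol relied on to keep the Z geometry of the angelate from isomerising to the tiglate.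

Compound list
1 | 5-bromo-2-hydroxybenzaldehyde | O=Cc1cc(Br)ccc1O | starting material
2 | 5-bromo-2-{[tri(propan-2-yl)silyl]oxy}benzaldehyde | O=Cc1cc(Br)ccc1O[Si](C(C)C)(C(C)C)C(C)C | intermediate
3 | ethynyltrimethylsilane | C#C[Si](C)(C)C | starting material
4 | (1S)-1-(5-bromo-2-{[tri(propan-2-yl)silyl]oxy}phenyl)-3-(trimethylsilyl)prop-2-yn-1-ol | C[Si](C)(C)C#C[C@@H](O)c1cc(Br)ccc1O[Si](C(C)C)(C(C)C)C(C)C | intermediate
5 | (1R)-1-(5-bromo-2-{[tri(propan-2-yl)silyl]oxy}phenyl)prop-2-yn-1-ol | C#C[C@@H](O)c1cc(Br)ccc1O[Si](C(C)C)(C(C)C)C(C)C | intermediate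
6 | (1R)-1-(5-bromo-2-{[tri(propan-2-yl)silyl]oxy}phenyl)-4-(dicyclohexylamino)but-2-yn-1-ol | C(#C[C@@H](O)c1cc(Br)ccc1O[Si](C(C)C)(C(C)C)C(C)C)CN(C1CCCCC1)C1CCCCC1 | intermediate
7 | (1R)-1-(5-bromo-2-{[tri(propan-2-yl)silyl]oxy}phenyl)buta-2,3-dien-1-ol | C=C=C[C@@H](O)c1cc(Br)ccc1O[Si](C(C)C)(C(C)C)C(C)C | intermediate
8 | 4-bromo-2-[(1R)-1-hydroxybuta-2,3-dien-1-yl]phenol | C=C=C[C@@H](O)c1cc(Br)ccc1O | intermediate
9 | carbon monoxide | [C-]#[O+] | starting material
10 | (3aS,8bS)-7-bromo-3-methylidene-3a,8b-dihydrofuro[3,2-b][1]benzofuran-2(3H)-one (cis-fused alpha-methylene lactone) | C=C1C(=O)O[C@H]2c3cc(Br)ccc3O[C@@H]12 | intermediate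
11 | (3aS,8bS)-7-(1-ethoxyethenyl)-3-methylidene-3a,8b-dihydrofuro[3,2-b][1]benzofuran-2(3H)-one | C=C1C(=O)O[C@H]2c3cc(C(=C)OCC)ccc3O[C@@H]12 | intermediate
12 | (3aS,8bS)-7-acetyl-3-methylidene-3a,8b-dihydrofuro[3,2-b][1]benzofuran-2(3H)-one | C=C1C(=O)O[C@H]2c3cc(C(C)=O)ccc3O[C@@H]12 | intermediate
13 | lithium 2-[(2S,3S)-5-acetyl-3-hydroxy-2,3-dihydro-1-benzofuran-2-yl]prop-2-enoate | [Li+].C=C(C(=O)[O-])[C@@H]1Oc2ccc(C(C)=O)cc2[C@@H]1O | intermediate
14 | methyl 2-[(2S,3S)-5-acetyl-3-hydroxy-2,3-dihydro-1-benzofuran-2-yl]prop-2-enoate | C=C(C(=O)OC)[C@@H]1Oc2ccc(C(C)=O)cc2[C@@H]1O | intermediate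
15 | methyl 2-[(2S,3S)-5-acetyl-3-(acetyloxy)-2,3-dihydro-1-benzofuran-2-yl]prop-2-enoate | C=C(C(=O)OC)[C@@H]1Oc2ccc(C(C)=O)cc2[C@@H]1OC(C)=O | intermediate
16 | methyl 2-[(2S,3S)-3-(acetyloxy)-5-[(1S)-1-hydroxyethyl]-2,3-dihydro-1-benzofuran-2-yl]prop-2-enoate | C=C(C(=O)OC)[C@@H]1Oc2ccc([C@H](C)O)cc2[C@@H]1OC(C)=O | intermediate
17 | angelic acid, (2Z)-2-methylbut-2-enoic acid | C/C=C(/C)C(=O)O | starting material
18 | (2Z)-2-methylbut-2-enoic 2,4,6-trichlorobenzoic anhydride | C/C=C(/C)C(=O)OC(=O)c1c(Cl)cc(Cl)cc1Cl | intermediate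
19 | methyl 2-[(2S,3S)-3-(acetyloxy)-5-[(1S)-1-{[(2Z)-2-methylbut-2-enoyl]oxy}ethyl]-2,3-dihydro-1-benzofuran-2-yl]prop-2-enoate | C=C(C(=O)OC)[C@@H]1Oc2ccc([C@H](C)OC(=O)/C(C)=C\C)cc2[C@@H]1OC(C)=O | target

Total step count: 10 steps.
Longest linear sequence: 10 steps, from 1 to 19.

Steps most likely to fail

1. Step 6 (the cascade). Three processes may compete with it:
- 5-endo addition of the C3 hydroxyl to the allene terminus;
- ionisation of the benzylic hydroxyl in acetic acid;
- interception of the acylpalladium by acetate or chloride before the hydroxyl closes the lactone.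

Fallback with known chemistry: setting out from 8, iodoetherification of the allene with N-iodosuccinimide and NaHCO3 in MeCN at −20 °C is an electrophilic halocyclisation of a hydroxy allene, with iodine going to the central carbon and the phenol oxygen to the inner carbon. It should give (2R,3S)-5-bromo-2-(1-iodoethenyl)-2,3-dihydro-1-benzofuran-3-ol F1 together with its C2 epimer. Carbonylative lactonisation of the vinyl iodide (Pd(PPh3)4, CO 1 atm, K2CO3, THF, 50 °C), a standard entry to alpha-methylene lactones, should then convert the cis isomer into 10, where the route is rejoined. The trans epimer cannot lactonise and is removed by chromatography. The vinyl iodide should react with zerovalent palladium far faster than the aryl bromide.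

2. Step 8 (lactone opening, methylation, acetylation). Hydroxy ester 14 may relactonise while the carboxylate is being methylated or before acetylation is complete.

Fallback: the C3 oxygen is capped before the ester is made. Setting out from 12, saponification as in step 8 gives 13. The dry salt is silylated (TBSCl, imidazole, DMF) to tert-butyl(dimethyl)silyl 2-[(2S,3S)-5-acetyl-3-{[tert-butyl(dimethyl)silyl]oxy}-2,3-dihydro-1-benzofuran-2-yl]prop-2-enoate F2. K2CO3 in aqueous MeOH at 0 °C cleaves only the silyl ester and gives 2-[(2S,3S)-5-acetyl-3-{[tert-butyl(dimethyl)silyl]oxy}-2,3-dihydro-1-benzofuran-2-yl]prop-2-enoic acid F3, which cannot lactonise. MeI and K2CO3 in DMF give methyl 2-[(2S,3S)-5-acetyl-3-{[tert-butyl(dimethyl)silyl]oxy}-2,3-dihydro-1-benzofuran-2-yl]prop-2-enoate F4. HF·pyridine in THF at 0 °C then releases 14 under non-basic conditions, and Ac2O with DMAP added to the same flask gives 15, where the route is rejoined.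

3. Step 7 (Stille coupling on the methylene lactone). Three processes may interfere:
- Heck-type insertion of the arylpalladium into the strained exocyclic methylene of a second molecule;
- attack of phosphine or zerovalent palladium on the allylic aryl ether;
- thermal oligomerisation of the methylene lactone.

Fallback: the order is changed so that the coupling meets the less electrophilic open-chain acrylate, at the price of exposing the cis acetate to heat. Setting out from 10, the sequence of step 8 (LiOH; MeI; Ac2O) should lead through lithium 2-[(2S,3S)-5-bromo-3-hydroxy-2,3-dihydro-1-benzofuran-2-yl]prop-2-enoate F5 and methyl 2-[(2S,3S)-5-bromo-3-hydroxy-2,3-dihydro-1-benzofuran-2-yl]prop-2-enoate F6 to methyl 2-[(2S,3S)-3-(acetyloxy)-5-bromo-2,3-dihydro-1-benzofuran-2-yl]prop-2-enoate F7. Stille coupling of F7 with tributyl(1-ethoxyvinyl)stannane (PdCl2(PPh3)2, toluene, 90 °C) gives methyl 2-[(2S,3S)-3-(acetyloxy)-5-(1-ethoxyethenyl)-2,3-dihydro-1-benzofuran-2-yl]prop-2-enoate F8, and hydrolysis with dilute HCl in THF returns to the route at 15.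

Further compounds
F1 | step 6 | (2R,3S)-5-bromo-2-(1-iodoethenyl)-2,3-dihydro-1-benzofuran-3-ol | C=C(I)[C@@H]1Oc2ccc(Br)cc2[C@@H]1O
F2 | step 8 | tert-butyl(dimethyl)silyl 2-[(2S,3S)-5-acetyl-3-{[tert-butyl(dimethyl)silyl]oxy}-2,3-dihydro-1-benzofuran-2-yl]prop-2-enoate | C=C(C(=O)O[Si](C)(C)C(C)(C)C)[C@@H]1Oc2ccc(C(C)=O)cc2[C@@H]1O[Si](C)(C)C(C)(C)C
F3 | step 8 | 2-[(2S,3S)-5-acetyl-3-{[tert-butyl(dimethyl)silyl]oxy}-2,3-dihydro-1-benzofuran-2-yl]prop-2-enoic acid | C=C(C(=O)O)[C@@H]1Oc2ccc(C(C)=O)cc2[C@@H]1O[Si](C)(C)C(C)(C)C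
F4 | step 8 | methyl 2-[(2S,3S)-5-acetyl-3-{[tert-butyl(dimethyl)silyl]oxy}-2,3-dihydro-1-benzofuran-2-yl]prop-2-enoate | C=C(C(=O)OC)[C@@H]1Oc2ccc(C(C)=O)cc2[C@@H]1O[Si](C)(C)C(C)(C)C
F5 | step 7 | lithium 2-[(2S,3S)-5-bromo-3-hydroxy-2,3-dihydro-1-benzofuran-2-yl]prop-2-enoate | [Li+].C=C(C(=O)[O-])[C@@H]1Oc2ccc(Br)cc2[C@@H]1O
F6 | step 7 | methyl 2-[(2S,3S)-5-bromo-3-hydroxy-2,3-dihydro-1-benzofuran-2-yl]prop-2-enoate | C=C(C(=O)OC)[C@@H]1Oc2ccc(Br)cc2[C@@H]1O
F7 | step 7 | methyl 2-[(2S,3S)-3-(acetyloxy)-5-bromo-2,3-dihydro-1-benzofuran-2-yl]prop-2-enoate | C=C(C(=O)OC)[C@@H]1Oc2ccc(Br)cc2[C@@H]1OC(C)=O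
F8 | step 7 | methyl 2-[(2S,3S)-3-(acetyloxy)-5-(1-ethoxyethenyl)-2,3-dihydro-1-benzofuran-2-yl]prop-2-enoate | C=C(C(=O)OC)[C@@H]1Oc2ccc(C(=C)OCC)cc2[C@@H]1OC(C)=O
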